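**Retrosynthetic overview**

- Target 18 comes from flavone 17 by oxidative demethylation of the C3'/C6' para-dimethoxy pair of ring B, and 17 comes from the 3,5,7-trimethoxyflavone 15 by cleavage of the 5-OMe.
- Ring C (the pyranone) is the only ring built: O1–C2 closure and C2–C3 dehydrogenation of the 2'-hydroxychalcone 13. Rings A and B enter as arenes.
- Chalcone 13 comes from insertion of 3,5-dimethoxybenzyne (from silyl triflate 6) into the carboxyl group of the α-methoxycinnamic acid 10, forming O1–C8a and C4a–C4 in one operation.
- The feature used: O1–C8a and C4a–C4 sit on neighbouring carbons of ring A, and the C5 methoxy next to C4a polarises the aryne so that the carboxylate oxygen goes to C8a and the acyl group to C4a.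
- Triflate 6 comes from 3,5-dimethoxyphenol (bromination, O-silylation, retro-Brook shift and triflation); acid 10 comes from aldehyde 7 and methyl methoxyacetate 8.

Key step: step 5

Assumption: 2,3,4,6-tetramethoxybenzaldehyde is taken as a catalogue compound; the target has no stereocenter, and the Z geometry of 9, 10 and 13 is the expected one and is erased in step 6.

**Route**

Step 1
Reactants: 1 3,5-dimethoxyphenol
Product: 2 2-bromo-3,5-dimethoxyphenol
Conditions: NBS (1.0 equiv), CH2Cl2, −78 °C to rt
Reagents that add atoms: N-bromosuccinimide, O=C1CCC(=O)N1Br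
Why: Electrophilic aromatic bromination, in which hydrogen bonding of the phenol to NBS in CH2Cl2 at low temperature should direct bromine to the position ortho to OH and para to a methoxy group, one equivalent keeping it at monobromination and chromatography removing any 4-bromo isomer.

Step 2
Reactants: 2 2-bromo-3,5-dimethoxyphenol
Product: 3 (2-bromo-3,5-dimethoxyphenoxy)trimethylsilane
Conditions: (Me3Si)2NH (1.2 equiv), THF, 70 °C; concentrate
Reagents that add atoms: hexamethyldisilazane, C[Si](C)(C)N[Si](C)(C)C
Why: O-silylation of a phenol with hexamethyldisilazane, driven by loss of ammonia, should give the trimethylsilyl ether cleanly enough to be used crude.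

Step 3
Reactants: 3 (2-bromo-3,5-dimethoxyphenoxy)trimethylsilane
Product: 6 3,5-dimethoxy-2-(trimethylsilyl)phenyl trifluoromethanesulfonate, via aryllithium 4 (not isolated), via lithium 2-silylphenoxide 5 (not isolated)
Conditions: n-BuLi (1.1 equiv), THF, −100 to −80 °C; then Tf2O (1.2 equiv), −100 to −80 °C; aq NaHCO3
Reagents that add atoms: n-butyllithium, [Li]CCCC (lithium, found only in 4 and 5); trifluoromethanesulfonic anhydride, O=S(=O)(OS(=O)(=O)C(F)(F)F)C(F)(F)F
Why: Bromine–lithium exchange gives an aryllithium that takes the silyl group from the neighbouring oxygen (retro-Brook 1,3 O-to-C shift), and the lithium phenoxide so formed is O-sulfonylated by Tf2O, the low temperature keeping the aryllithium from reacting with 1-bromobutane.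

Step 4
Reactants: 7 2,3,4,6-tetramethoxybenzaldehyde; 8 methyl methoxyacetate (4 equiv)
Product: 10 (Z)-2-methoxy-3-(2,3,4,6-tetramethoxyphenyl)acrylic acid, via methyl ester 9 (not isolated)
Conditions: NaOMe (3 equiv), MeOH, reflux; then aq NaOH, 60 °C; then HCl to pH 2, crystallise
Reagents that add atoms: sodium hydroxide, [Na+].[OH-] (oxygen of the acid OH)
Why: Claisen-type aldol condensation of the ester enolate with a non-enolisable aldehyde followed by E1cB dehydration should give the conjugated α-methoxycinnamate with the aryl group trans to the ester (Z), and hydroxide then saponifies the methyl ester in the same flask.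

Step 5
Reactants: 6 3,5-dimethoxy-2-(trimethylsilyl)phenyl trifluoromethanesulfonate (1.5 equiv); 10 (Z)-2-methoxy-3-(2,3,4,6-tetramethoxyphenyl)acrylic acid
Product: 13 (Z)-1-(2-hydroxy-4,6-dimethoxyphenyl)-2-methoxy-3-(2,3,4,6-tetramethoxyphenyl)prop-2-en-1-one, via 3,5-dimethoxybenzyne 11 (not isolated), via cesium aryl anion 12 (not isolated)
Conditions: CsF (4 equiv), THF, 125 °C, sealed tube; aq NH4Cl
Reagents that add atoms: cesium fluoride, [Cs+].[F-] (cesium, found only in 12)
Why: Fluoride attacks the silicon of 6 and expels triflate to give aryne 11, to which the cesium carboxylate of 10 adds through oxygen at the aryne carbon remote from the flanking methoxy group (the future C8a), leaving aryl anion 12 at the future C4a. That anion attacks the neighbouring ester carbonyl through a four-membered transition state and the adduct collapses with cleavage of the acyl–oxygen bond to the ketone phenoxide, an anionic Fries-type 1,3 O-to-C acyl shift, so that O1–C8a and C4a–C4 form in one operation. The closest known reaction type is the insertion of arynes into the C–O bond of carboxylic acids, which gives ortho-hydroxyaryl ketones with CsF in hot THF. No ring is closed and no stereocenter is formed; the Z alkene, the C3 methoxy group and ring B are carried through untouched. The step needs regioselective addition to the aryne, which the C5 methoxy group should secure by distorting the aryne so that its far carbon is the more electrophilic one and by stabilising the anion beside it inductively. It also needs acyl transfer to outrun protonation of 12 and conjugate addition to the enone, which the aprotic medium at 125 °C, the absence of free acid under excess CsF and the shielding of the β-carbon by the 2,6-dimethoxyaryl group should favour.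

Step 6
Reactants: 13 (Z)-1-(2-hydroxy-4,6-dimethoxyphenyl)-2-methoxy-3-(2,3,4,6-tetramethoxyphenyl)prop-2-en-1-one
Product: 15 3,5,7-trimethoxy-2-(2,3,4,6-tetramethoxyphenyl)-4H-chromen-4-one, via 3-methoxyflavanone 14 (not isolated)
Conditions: I2 (10 mol%), DMSO, 130 °C; aq Na2S2O3
Reagents that add atoms: none
Why: Iodine-catalysed oxidative cyclisation of a 2'-hydroxychalcone in DMSO, in which 6-endo oxa-Michael closure (O1–C2) gives the flavanone and iodine-mediated dehydrogenation installs C2=C3 while DMSO reoxidises HI to I2; both transient stereocenters and the alkene geometry are erased.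

Step 7
Reactants: 15 3,5,7-trimethoxy-2-(2,3,4,6-tetramethoxyphenyl)-4H-chromen-4-one
Product: 17 5-hydroxy-3,7-dimethoxy-2-(2,3,4,6-tetramethoxyphenyl)-4H-chromen-4-one, via aryloxydichloroborane 16 (not isolated)
Conditions: BCl3 (1.3 equiv, 1 M in CH2Cl2), CH2Cl2, −78 to 0 °C; aq HCl
Reagents that add atoms: boron trichloride, ClB(Cl)Cl (boron and chlorine, found only in 16)
Why: Chelation-controlled ether cleavage, in which BCl3 bridges the C4 carbonyl and the peri 5-methoxy oxygen in a six-membered chelate and chloride removes that methyl group by SN2, while the 7-methoxyl, the ring B methoxyls and the less well placed 3-methoxyl should survive at low temperature with little excess reagent.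

Step 8
Reactants: 17 5-hydroxy-3,7-dimethoxy-2-(2,3,4,6-tetramethoxyphenyl)-4H-chromen-4-one
Product: 18 2-(5-hydroxy-3,7-dimethoxy-4-oxo-4H-chromen-2-yl)-3,5-dimethoxycyclohexa-2,5-diene-1,4-dione
Conditions: (NH4)2Ce(NO3)6 (2.5 equiv), MeCN/H2O, 0 °C
Reagents that add atoms: water, O
Why: Oxidative demethylation by tetravalent cerium, in which single-electron oxidation of the electron-rich ring B, ipso attack of water at C3' and C6' (its only para-related methoxy pair) and loss of methanol give the 2,6-dimethoxy-1,4-benzoquinone, while ring A, deactivated by the pyranone carbonyl and carrying a hydrogen-bonded phenol, should be left alone.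

**Compound list**

1 | 3,5-dimethoxyphenol | COc1cc(O)cc(OC)c1 | starting material
2 | 2-bromo-3,5-dimethoxyphenol | COc1cc(O)c(Br)c(OC)c1 | intermediate
3 | (2-bromo-3,5-dimethoxyphenoxy)trimethylsilane | COc1cc(O[Si](C)(C)C)c(Br)c(OC)c1 | intermediate
4 | [2,4-dimethoxy-6-(trimethylsilyloxy)phenyl]lithium | COc1cc(O[Si](C)(C)C)c([Li])c(OC)c1 | intermediate (not isolated)
5 | lithium 3,5-dimethoxy-2-(trimethylsilyl)phenoxide | [Li+].[O-]c1cc(OC)cc(OC)c1[Si](C)(C)C | intermediate (not isolated)
6 | 3,5-dimethoxy-2-(trimethylsilyl)phenyl trifluoromethanesulfonate | COc1cc(OC)c([Si](C)(C)C)c(OS(=O)(=O)C(F)(F)F)c1 | intermediate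
7 | 2,3,4,6-tetramethoxybenzaldehyde | COc1cc(OC)c(C=O)c(OC)c1OC | starting material
8 | methyl methoxyacetate | COCC(=O)OC | starting material
9 | methyl (Z)-2-methoxy-3-(2,3,4,6-tetramethoxyphenyl)acrylate | COC(=O)/C(OC)=C/c1c(OC)cc(OC)c(OC)c1OC | intermediate (not isolated)
10 | (Z)-2-methoxy-3-(2,3,4,6-tetramethoxyphenyl)acrylic acid | OC(=O)/C(OC)=C/c1c(OC)cc(OC)c(OC)c1OC | intermediate
11 | 3,5-dimethoxybenzyne | COC1=CC(OC)=CC#C1 | intermediate (not isolated)
12 | cesium 2,4-dimethoxy-6-{[(Z)-2-methoxy-3-(2,3,4,6-tetramethoxyphenyl)prop-2-enoyl]oxy}benzen-1-ide | [Cs+].COc1cc(OC)[c-]c(OC(=O)/C(OC)=C/c2c(OC)cc(OC)c(OC)c2OC)c1 | intermediate (not isolated)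
13 | (Z)-1-(2-hydroxy-4,6-dimethoxyphenyl)-2-methoxy-3-(2,3,4,6-tetramethoxyphenyl)prop-2-en-1-one | COc1cc(O)c(C(=O)/C(OC)=C/c2c(OC)cc(OC)c(OC)c2OC)c(OC)c1 | intermediate
14 | 3,5,7-trimethoxy-2-(2,3,4,6-tetramethoxyphenyl)chroman-4-one (mixture of C2/C3 diastereomers) | COc1cc(OC)c2c(c1)OC(c1c(OC)cc(OC)c(OC)c1OC)C(OC)C2=O | intermediate (not isolated)
15 | 3,5,7-trimethoxy-2-(2,3,4,6-tetramethoxyphenyl)-4H-chromen-4-one | COc1cc(OC)c2c(c1)oc(-c1c(OC)cc(OC)c(OC)c1OC)c(OC)c2=O | intermediate
16 | 5-(dichloroboryloxy)-3,7-dimethoxy-2-(2,3,4,6-tetramethoxyphenyl)-4H-chromen-4-one | COc1cc(OB(Cl)Cl)c2c(c1)oc(-c1c(OC)cc(OC)c(OC)c1OC)c(OC)c2=O | intermediate (not isolated)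
17 | 5-hydroxy-3,7-dimethoxy-2-(2,3,4,6-tetramethoxyphenyl)-4H-chromen-4-one | COc1cc(O)c2c(c1)oc(-c1c(OC)cc(OC)c(OC)c1OC)c(OC)c2=O | intermediate
18 | 2-(5-hydroxy-3,7-dimethoxy-4-oxo-4H-chromen-2-yl)-3,5-dimethoxycyclohexa-2,5-diene-1,4-dione | COC1=CC(=O)C(c2oc3cc(OC)cc(O)c3c(=O)c2OC)=C(OC)C1=O | target

**Step count and risks**

Total steps: 8. Longest linear sequence: 7 steps (steps 1, 2, 3, 5, 6, 7, 8 from 3,5-dimethoxyphenol); the ring B branch is step 4.

Most likely to fail, first: step 5. The aryl anion 12 may be protonated before the acyl group migrates, so that the reaction stops at the aryl ester, or the aryne may be consumed by the enol ether double bond of 10. The fallback forms the C4a–C4 bond by Friedel–Crafts acylation and sets out from acid 10. Trifluoroacetic anhydride in CH2Cl2 at room temperature converts 10 into (Z)-2-methoxy-3-(2,3,4,6-tetramethoxyphenyl)acrylic trifluoroacetic anhydride F1, not isolated. F1 acylates commercial 1,3,5-trimethoxybenzene (COc1cc(OC)cc(OC)c1) to give (Z)-2-methoxy-3-(2,3,4,6-tetramethoxyphenyl)-1-(2,4,6-trimethoxyphenyl)prop-2-en-1-one F2. BCl3 (1.1 equiv, CH2Cl2, −78 to 0 °C) then removes one of the two equivalent methyl groups ortho to the ketone by chelation, through (Z)-1-[2-(dichloroboryloxy)-4,6-dimethoxyphenyl]-2-methoxy-3-(2,3,4,6-tetramethoxyphenyl)prop-2-en-1-one F3, hydrolysed on work-up. The route is rejoined at chalcone 13.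

Second: step 6. The I2/DMSO couple may iodinate the activated C5'–H of ring B or C6/C8 of ring A, or the reaction may stall at the flavanone because the β-carbon is shielded and the dehydrogenation is slow. The fallback separates ring closure from dehydrogenation and avoids electrophilic iodine. It sets out from chalcone 13, which NaOAc in refluxing EtOH should close by oxa-Michael addition to flavanone 14, now isolated as the diastereomer mixture. 2,3-Dichloro-5,6-dicyano-1,4-benzoquinone in refluxing 1,4-dioxane then removes the C2 and C3 hydrogens, and the route is rejoined at flavone 15. No compound outside the list is made (F0).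

Third: step 4. Aldol addition of the ester enolate to the hindered, electron-rich aldehyde is reversible and may lie on the side of the starting materials, while self-condensation of methyl methoxyacetate uses up the reagent. The fallback replaces the condensation by a Horner–Wadsworth–Emmons olefination and sets out from aldehyde 7. Commercial methyl 2-(dimethoxyphosphoryl)-2-methoxyacetate (COC(=O)C(OC)P(=O)(OC)OC), deprotonated with NaH in THF at 0 °C to room temperature, should give ester 9, which is isolated here. LiOH in THF/H2O then saponifies it and crystallisation gives the Z acid, so the route is rejoined at 10 by way of 9. Any E isomer carried along would not matter, since the geometry is erased in step 6. No compound outside the list is made (F0).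

**Further compounds**

F1 | step 5 | (Z)-2-methoxy-3-(2,3,4,6-tetramethoxyphenyl)acrylic trifluoroacetic anhydride | FC(F)(F)C(=O)OC(=O)/C(OC)=C/c1c(OC)cc(OC)c(OC)c1OC
F2 | step 5 | (Z)-2-methoxy-3-(2,3,4,6-tetramethoxyphenyl)-1-(2,4,6-trimethoxyphenyl)prop-2-en-1-one | COc1cc(OC)c(C(=O)/C(OC)=C/c2c(OC)cc(OC)c(OC)c2OC)c(OC)c1
F3 | step 5 | (Z)-1-[2-(dichloroboryloxy)-4,6-dimethoxyphenyl]-2-methoxy-3-(2,3,4,6-tetramethoxyphenyl)prop-2-en-1-one | COc1cc(OB(Cl)Cl)c(C(=O)/C(OC)=C/c2c(OC)cc(OC)c(OC)c2OC)c(OC)c1
F0 | step 6 | none | none
F0 | step 4 | none | none
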